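Read one constant off Wednesday's run, where [reagent] is lowest. Its target reading at 10.0 min, set against the mean [substrate] and mean [reagent] of that interval, gives a second-order constant of 0.104 /M/min, a reading that carries the scatter.

| setting | Wednesday's | Friday's | grey | teal |
|---|---|---|---|---|
| substrate | 0.50 M | 0.50 M | 0.50 M | 0.50 M |
| reagent | 0.25 M | 0.45 M | 0.300 M | 0.550 M |
| remark | run made earlier | run made earlier |  |  |
| time |  |  | 15 min | 25 min |

- Wednesday's (time / min: target / %): 1.33: 4; 3.00: 5; 6.00: 13; 10.0: 19; 12.0: 19; 20.0: 26
- Friday's (time / min: target / %): 3.00: 9; 6.00: 18; 8.00: 25; 12.0: 28; 15.0: 33; 20.0: 40

(each reading ± 1.5 percentage points)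

- the flask that ends with the higher amount of target, in percent of the substrate charged, or "neither" when 2 percentage points or less lies between them (grey / teal / neither)
- final target, as a percentage of the substrate charged, in grey
- final target, as a percentage of the substrate charged, in teal

- a reading or a percentage of target counts all its forms, free or not

With teal's charge, that reading gives the pseudo-first-order half-life of substrate, ln(2) divided by the constant times the [reagent] present: 12.2 min. Start with the main step alone. At charged [reagent], teal's target reaches 76.0% in 25 min. Put that answer back, with [reagent] lowered to its mean, and teal reaches 60.7%.

Now add a second process. The same two rounds on Friday's run give 46.1% at 20.0 min, but the reading is 40%, lower by a share of 13.3%. The readings do not show where that goes. My own assumption scales this loss with [reagent] times time, which puts teal at 48.4%.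

The forecast gives 26% for grey (23% to 29%) and 50% for teal (44% to 55%), with teal ending higher. It notes that “the apparent k drifts down with time and with more reagent”.

Teal ends higher, at 41.7% against grey's 24.7%, and teal stands 8.3 percentage points under the forecast.

    substrate + reagent → target (k = 0.110 /M/min)
    substrate + 2 reagent → side product (k = 0.0870 /M²/min)
    crystals ⇌ target, rate k3*(cs3 - [target]) while solid is left; crystals form when [target] > cs3 (solubility = 0.170 M, k = 1.00 /min)
    reagent + target → over-reaction product (k = 0.0370 /M/min)

The half-life of substrate by the main step, the quantity first reckoned from the reading as 12.2 min, is 11 min at teal's charge by the hidden constant; at the end of teal, with reagent at 27.3% of its charge and side product at 13.0%, it has grown to 42.0 min, longer than teal's 25 min. At the end of grey, with reagent at 39.9% of its charge, the same reckoning gives 52.7 min, longer than grey's 15 min, with side product at 4.29%.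

(All runs are calculated on assumed constants, and the scatter is random.)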